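The route rests on disconnecting the C8–C9 bond of the cyclopentenone, whose C9 carbonyl sits between the ring C10=C11 cis-alkene and the exocyclic C7=C8 alkene (C1 = ester carbon, C12 = quaternary carbinol carbon). A cationic rhodium bisphosphine catalyst is to add the formyl C9–H bond of a Z-enal across the C7≡C8 alkyne, closing the five-membered ring C8–C12 and fixing the 7E geometry in one operation, with no enolate next to the C12 oxygen. The precursor is an acyclic enyne: C12 carries a triethylsilyloxy group, the (2Z,5Z)-octadienyl chain, the Z-enal arm and the alkyne joined to the (4R,5Z)-acetoxy ester chain.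

Key step: step 20

Remark: atom numbers follow the prostanoid convention (C1 = methyl ester carbon, ring = C8–C12, C20 = terminal methyl). The target is read as 4R,12S with 5Z,7E,14Z,17Z; the precursor 23 and the cyclised product 24 carry the same descriptors, so no structure needed correcting. PMB = 4-methoxybenzyl, TES = triethylsilyl.

**Route**

Step 1
Reactants: 1 2-methylenepropane-1,3-diol
Product: 2 2-{[(4-methoxybenzyl)oxy]methyl}prop-2-en-1-ol
Conditions: 1 (2 equiv), NaH (1 equiv), PMBCl (1 equiv), Bu4NI (cat.), THF/DMF, 0 °C to rt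
Reagents that add atoms: 4-methoxybenzyl chloride, COc1ccc(CCl)cc1
Why: Williamson ether synthesis on the monoalkoxide of a symmetrical diol used in excess should give mainly the monoether, and no stereocentre is involved.

Step 2
Reactants: 2 2-{[(4-methoxybenzyl)oxy]methyl}prop-2-en-1-ol
Product: 3 [(2S)-2-{[(4-methoxybenzyl)oxy]methyl}oxiran-2-yl]methanol
Conditions: Ti(OiPr)4 (10 mol %), L-(+)-diethyl tartrate (12 mol %), tBuOOH (2 equiv), 4 Å MS, CH2Cl2, −20 °C
Reagents that add atoms: tert-butyl hydroperoxide, CC(C)(C)OO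
Why: Katsuki–Sharpless asymmetric epoxidation: the allylic hydroxyl binds to the titanium tartrate complex, and with L-(+)-diethyl tartrate oxygen should be delivered to the alkene face that gives (S)-2-methylglycidol from 2-methylprop-2-en-1-ol, which here sets the future C12 (S in 3).

Step 3
Reactants: 3 [(2S)-2-{[(4-methoxybenzyl)oxy]methyl}oxiran-2-yl]methanol
Product: 4 (2R)-2-{[(4-methoxybenzyl)oxy]methyl}pent-4-yne-1,2-diol
Conditions: LiC≡CH·H2NCH2CH2NH2 (4 equiv), DMSO, rt; aq. NH4Cl
Reagents that add atoms: lithium acetylide–ethylenediamine complex, [Li+].[C-]#C.NCCN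
Why: Epoxide ring opening by acetylide is an SN2 attack at the unsubstituted oxirane carbon, so the C–O bond at the quaternary carbon is never broken (the descriptor becomes R only through changed priorities), and the Payne rearrangement open to the alkoxide of this 2,2-disubstituted glycidol is degenerate and cannot erode the ee.

Step 4
Reactants: 4 (2R)-2-{[(4-methoxybenzyl)oxy]methyl}pent-4-yne-1,2-diol; 5 1-bromopent-2-yne
Product: 6 (2R)-2-{[(4-methoxybenzyl)oxy]methyl}deca-4,7-diyne-1,2-diol
Conditions: CuI (20 mol %), K2CO3, Bu4NCl, DMF, rt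
Reagents that add atoms: none
Why: Copper-catalysed coupling of a terminal alkyne with a propargylic bromide (copper acetylide alkylation) forms the C15–C16 bond, tolerates the free diol and uses a base too weak to isomerise the skipped diyne.

Step 5
Reactants: 6 (2R)-2-{[(4-methoxybenzyl)oxy]methyl}deca-4,7-diyne-1,2-diol
Product: 7 (2R,4Z,7Z)-2-{[(4-methoxybenzyl)oxy]methyl}deca-4,7-diene-1,2-diol
Conditions: H2 (1 atm), Ni(OAc)2·4H2O/NaBH4 (P-2 nickel, 20 mol %), H2NCH2CH2NH2, EtOH, rt
Reagents that add atoms: none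
Why: Syn semi-hydrogenation of both alkynes on the amine-poisoned nickel boride surface should give the two Z alkenes (C14=C15 and C17=C18) while the PMB ether and the diol stay inert.

Step 6
Reactants: 7 (2R,4Z,7Z)-2-{[(4-methoxybenzyl)oxy]methyl}deca-4,7-diene-1,2-diol
Product: 8 (2S,4Z,7Z)-1-[(4-methoxybenzyl)oxy]-2-(triethylsilyloxy)-2-[(triethylsilyloxy)methyl]deca-4,7-diene
Conditions: Et3SiOTf (2.5 equiv), 2,6-lutidine (4 equiv), CH2Cl2, −78 to 0 °C
Reagents that add atoms: triethylsilyl trifluoromethanesulfonate, CC[Si](CC)(CC)OS(=O)(=O)C(F)(F)F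
Why: Silylation with a silyl triflate and a hindered pyridine base covers the tertiary hydroxyl as well as the primary one without touching the stereocentre.

Step 7
Reactants: 8 (2S,4Z,7Z)-1-[(4-methoxybenzyl)oxy]-2-(triethylsilyloxy)-2-[(triethylsilyloxy)methyl]deca-4,7-diene
Product: 9 (2S,4Z,7Z)-2-{[(4-methoxybenzyl)oxy]methyl}-2-(triethylsilyloxy)deca-4,7-dienal
Conditions: (COCl)2 (4 equiv), DMSO (8 equiv), CH2Cl2, −78 to −40 °C; Et3N, −78 °C to rt
Reagents that add atoms: none
Why: Swern oxidation with oxidative desilylation: the chlorosulfonium salt cleaves a primary triethylsilyl ether and oxidises it in the same flask, whereas the tertiary silyl ether and the PMB ether should stay, giving a non-enolisable α-silyloxy aldehyde.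

Step 8
Reactants: 9 (2S,4Z,7Z)-2-{[(4-methoxybenzyl)oxy]methyl}-2-(triethylsilyloxy)deca-4,7-dienal
Product: 10 (3R,5Z,8Z)-3-{[(4-methoxybenzyl)oxy]methyl}-3-(triethylsilyloxy)undeca-5,8-dien-1-yne
Conditions: dimethyl (1-diazo-2-oxopropyl)phosphonate (1.5 equiv), K2CO3 (2 equiv), MeOH, 0 °C to rt
Reagents that add atoms: dimethyl (1-diazo-2-oxopropyl)phosphonate, COP(=O)(OC)C(=[N+]=[N-])C(C)=O
Why: Seyferth–Gilbert homologation with the Ohira–Bestmann reagent converts the non-enolisable aldehyde into the terminal alkyne C8≡C7 under carbonate conditions that a tertiary triethylsilyl ether tolerates.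

Step 9
Reactants: 10 (3R,5Z,8Z)-3-{[(4-methoxybenzyl)oxy]methyl}-3-(triethylsilyloxy)undeca-5,8-dien-1-yne
Product: 11 (2R,4Z,7Z)-2-ethynyl-2-(triethylsilyloxy)deca-4,7-dien-1-ol
Conditions: DDQ (1.3 equiv), CH2Cl2/pH 7 buffer (10:1), 0 °C
Reagents that add atoms: none
Why: Oxidative cleavage of the electron-rich benzyl ether by DDQ (hydride abstraction, hydrolysis of the oxocarbenium ion) frees the primary alcohol without affecting the silyl ether, the alkyne or the skipped diene.

Step 10
Reactants: 11 (2R,4Z,7Z)-2-ethynyl-2-(triethylsilyloxy)deca-4,7-dien-1-ol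
Product: 12 (2R,4Z,7Z)-2-ethynyl-2-(triethylsilyloxy)deca-4,7-dienal
Conditions: Dess–Martin periodinane (1.5 equiv), NaHCO3, CH2Cl2, 0 °C to rt
Reagents that add atoms: none
Why: Dess–Martin oxidation works under buffered, non-basic conditions, and the α-carbon is quaternary, so the stereocentre cannot epimerise.

Step 11
Reactants: 12 (2R,4Z,7Z)-2-ethynyl-2-(triethylsilyloxy)deca-4,7-dienal
Product: 13 methyl (2Z,4S,6Z,9Z)-4-ethynyl-4-(triethylsilyloxy)dodeca-2,6,9-trienoate
Conditions: (CF3CH2O)2P(O)CH2CO2Me (1.3 equiv), KN(SiMe3)2 (1.25 equiv), 18-crown-6 (4 equiv), THF, −78 °C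
Reagents that add atoms: methyl bis(2,2,2-trifluoroethyl)phosphonoacetate, COC(=O)CP(=O)(OCC(F)(F)F)OCC(F)(F)F
Why: Still–Gennari variant of the Horner–Wadsworth–Emmons reaction: fast, irreversible elimination from the electron-poor phosphonate adduct under a dissociated potassium base should give the Z-enoate, creating the cis C10=C11 alkene.

Step 12
Reactants: 13 methyl (2Z,4S,6Z,9Z)-4-ethynyl-4-(triethylsilyloxy)dodeca-2,6,9-trienoate
Product: 14 (2Z,4S,6Z,9Z)-4-ethynyl-4-(triethylsilyloxy)dodeca-2,6,9-trien-1-ol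
Conditions: iBu2AlH (2.5 equiv), CH2Cl2, −78 °C; aq. KNaC4H4O6
Reagents that add atoms: none
Why: 1,2-Reduction of the conjugated ester by the aluminium hydride at low temperature gives the Z-allylic alcohol without moving the double bond, at a stage where the molecule holds no other ester.

Step 13
Reactants: 15 methyl 4-chloro-4-oxobutanoate; 16 bis(trimethylsilyl)acetylene
Product: 17 methyl 4-oxo-6-(trimethylsilyl)hex-5-ynoate
Conditions: AlCl3 (1.1 equiv), CH2Cl2, 0 °C
Reagents that add atoms: none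
Why: Friedel–Crafts-type acylation of an alkynylsilane: the acylium ion attacks the silicon-bearing carbon (β-silyl stabilisation) and one silyl group leaves as the chloride, giving the silyl ynone.

Step 14
Reactants: 17 methyl 4-oxo-6-(trimethylsilyl)hex-5-ynoate
Product: 18 methyl (4R)-4-hydroxy-6-(trimethylsilyl)hex-5-ynoate
Conditions: Ru[(R,R)-TsDPEN](p-cymene) (amido complex, 1 mol %), iPrOH, rt
Reagents that add atoms: none
Why: Noyori asymmetric transfer hydrogenation: the ruthenium hydride with the (R,R)-diamine ligand transfers hydride and proton through a six-membered transition state in which the alkynyl group plays the part of the aryl group of an aryl ketone, which by analogy with simple alkyl alkynyl ketones should set C4 as R.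

Step 15
Reactants: 18 methyl (4R)-4-hydroxy-6-(trimethylsilyl)hex-5-ynoate
Product: 19 methyl (4R)-4-acetoxy-6-(trimethylsilyl)hex-5-ynoate
Conditions: Ac2O, pyridine, DMAP (cat.), CH2Cl2, 0 °C
Reagents that add atoms: acetic anhydride, CC(=O)OC(C)=O
Why: DMAP-catalysed acylation of the secondary alcohol installs the C4 acetate of the target with retention and removes the risk of lactonisation of the γ-hydroxy ester.

Step 16
Reactants: 19 methyl (4R)-4-acetoxy-6-(trimethylsilyl)hex-5-ynoate
Product: 20 methyl (4R)-4-acetoxy-6-iodohex-5-ynoate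
Conditions: N-iodosuccinimide (1.2 equiv), AgNO3 (10 mol %), DMF, rt, dark
Reagents that add atoms: N-iodosuccinimide, O=C1CCC(=O)N1I
Why: Silver-catalysed iododesilylation of an alkynylsilane (silver acetylide formation, then electrophilic iodination) gives the 1-iodoalkyne directly and leaves the esters alone.

Step 17
Reactants: 20 methyl (4R)-4-acetoxy-6-iodohex-5-ynoate
Product: 21 methyl (4R,5Z)-4-acetoxy-6-iodohex-5-enoate
Conditions: 2-nitrobenzenesulfonylhydrazide (2.5 equiv), Et3N, THF/iPrOH, rt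
Reagents that add atoms: none
Why: Diimide reduction: diimide released from the sulfonylhydrazide transfers two hydrogens to the iodoalkyne in a concerted syn fashion, giving the (Z)-iodoalkene without cleaving the C–I bond or reducing the esters.

Step 18
Reactants: 14 (2Z,4S,6Z,9Z)-4-ethynyl-4-(triethylsilyloxy)dodeca-2,6,9-trien-1-ol; 21 methyl (4R,5Z)-4-acetoxy-6-iodohex-5-enoate
Product: 22 methyl (4R,5Z,9S,10Z)-4-acetoxy-12-hydroxy-9-[(2Z,5Z)-octa-2,5-dien-1-yl]-9-(triethylsilyloxy)dodeca-5,10-dien-7-ynoate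
Conditions: Pd(PPh3)4 (5 mol %), CuI (10 mol %), Et3N, THF (degassed), rt
Reagents that add atoms: none
Why: Sonogashira coupling (zerovalent palladium, copper acetylide) joins C7 to C6 with retention of the Z geometry of the iodoalkene, since oxidative addition into the C–I bond is much faster than ionisation of the allylic acetate and the tertiary amine is not a nucleophile for it.

Step 19
Reactants: 22 methyl (4R,5Z,9S,10Z)-4-acetoxy-12-hydroxy-9-[(2Z,5Z)-octa-2,5-dien-1-yl]-9-(triethylsilyloxy)dodeca-5,10-dien-7-ynoate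
Product: 23 methyl (4R,5Z,9S,10Z)-4-acetoxy-9-[(2Z,5Z)-octa-2,5-dien-1-yl]-12-oxo-9-(triethylsilyloxy)dodeca-5,10-dien-7-ynoate
Conditions: Dess–Martin periodinane (1.5 equiv), NaHCO3, CH2Cl2, 0 °C; used at once
Reagents that add atoms: none
Why: Dess–Martin oxidation of the primary allylic alcohol under buffered conditions gives the Z-enal without an enol or enolate intermediate that could isomerise C10=C11, and the C12 silyl ether prevents lactol formation.

Step 20
Reactants: 23 methyl (4R,5Z,9S,10Z)-4-acetoxy-9-[(2Z,5Z)-octa-2,5-dien-1-yl]-12-oxo-9-(triethylsilyloxy)dodeca-5,10-dien-7-ynoate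
Product: 24 methyl (4R,5Z,7E)-4-acetoxy-7-[(5S)-5-[(2Z,5Z)-octa-2,5-dien-1-yl]-2-oxo-5-(triethylsilyloxy)cyclopent-3-en-1-ylidene]hept-5-enoate
Conditions: [Rh(cod)2]BF4 (10 mol %), rac-BINAP (10 mol %), H2 then Ar (catalyst activation), CH2Cl2, 0 °C to rt
Reagents that add atoms: none
Why: Proposed new method: the cationic monovalent rhodium centre should insert into the formyl C9–H bond, the tethered alkyne should then insert syn into Rh–H (H to C7, Rh to C8) to give a six-membered acyl(alkenyl)rhodium metallacycle, and C8–C9 reductive elimination should release the ketone and the catalyst. The closest known reaction type is the rhodium-catalysed intramolecular hydroacylation of 5-alkynals to (E)-2-alkylidenecyclopentanones; a Z-enal as acyl donor combined with a conjugated enyne as acceptor has not been shown. The five-membered ring C8–C9–C10–C11–C12 closes in the 5-exo-dig mode, because the cis C10=C11 alkene and quaternary C12 hold C9 within reach of C8, whereas bonding to C7 would need an anti addition inside a six-membered ring. No stereocentre is formed and C4 and C12 are spectators; the exocyclic geometry follows from syn addition, which puts H7 cis and C6 trans to C9 (7E). The step needs chemoselectivity over decarbonylation and over Z to E isomerisation of C10=C11 and C5=C6, which the chelating bisphosphine, the weakly coordinating solvent, the low temperature and the proximity of the alkyne should secure; keeping the C12 oxygen as a silyl ether rules out propargylic ester migration on rhodium.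

Step 21
Reactants: 24 methyl (4R,5Z,7E)-4-acetoxy-7-[(5S)-5-[(2Z,5Z)-octa-2,5-dien-1-yl]-2-oxo-5-(triethylsilyloxy)cyclopent-3-en-1-ylidene]hept-5-enoate
Product: 25 methyl (4R,5Z,7E)-4-acetoxy-7-[(5S)-5-hydroxy-5-[(2Z,5Z)-octa-2,5-dien-1-yl]-2-oxocyclopent-3-en-1-ylidene]hept-5-enoate
Conditions: HF·pyridine, pyridine, THF, 0 °C to rt
Reagents that add atoms: none
Why: Fluoride-mediated desilylation with buffered HF·pyridine is mildly acidic, not basic, so the cross-conjugated dienone, the acetate and the methyl ester should survive while the tertiary silyl ether is cleaved.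

Step 22
Reactants: 25 methyl (4R,5Z,7E)-4-acetoxy-7-[(5S)-5-hydroxy-5-[(2Z,5Z)-octa-2,5-dien-1-yl]-2-oxocyclopent-3-en-1-ylidene]hept-5-enoate
Product: 26 methyl (4R,5Z,7E)-4-acetoxy-7-[(5S)-5-acetoxy-5-[(2Z,5Z)-octa-2,5-dien-1-yl]-2-oxocyclopent-3-en-1-ylidene]hept-5-enoate (target)
Conditions: Ac2O, DMAP, Et3N, CH2Cl2, rt
Reagents that add atoms: acetic anhydride, CC(=O)OC(C)=O
Why: DMAP-catalysed acylation (nucleophilic catalysis through the N-acetylpyridinium ion) esterifies the hindered tertiary alcohol without touching either stereocentre or the alkenes.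

**Compound list**

1 | 2-methylenepropane-1,3-diol | C=C(CO)CO | starting material
2 | 2-{[(4-methoxybenzyl)oxy]methyl}prop-2-en-1-ol | C=C(CO)COCc1ccc(OC)cc1 | intermediate
3 | [(2S)-2-{[(4-methoxybenzyl)oxy]methyl}oxiran-2-yl]methanol | COc1ccc(COC[C@]2(CO)CO2)cc1 | intermediate
4 | (2R)-2-{[(4-methoxybenzyl)oxy]methyl}pent-4-yne-1,2-diol | COc1ccc(COC[C@](O)(CO)CC#C)cc1 | intermediate
5 | 1-bromopent-2-yne | CCC#CCBr | starting material
6 | (2R)-2-{[(4-methoxybenzyl)oxy]methyl}deca-4,7-diyne-1,2-diol | COc1ccc(COC[C@](O)(CO)CC#CCC#CCC)cc1 | intermediate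
7 | (2R,4Z,7Z)-2-{[(4-methoxybenzyl)oxy]methyl}deca-4,7-diene-1,2-diol | COc1ccc(COC[C@](O)(CO)C/C=C\C/C=C\CC)cc1 | intermediate
8 | (2S,4Z,7Z)-1-[(4-methoxybenzyl)oxy]-2-(triethylsilyloxy)-2-[(triethylsilyloxy)methyl]deca-4,7-diene | COc1ccc(COC[C@](O[Si](CC)(CC)CC)(CO[Si](CC)(CC)CC)C/C=C\C/C=C\CC)cc1 | intermediate
9 | (2S,4Z,7Z)-2-{[(4-methoxybenzyl)oxy]methyl}-2-(triethylsilyloxy)deca-4,7-dienal | COc1ccc(COC[C@](O[Si](CC)(CC)CC)(C=O)C/C=C\C/C=C\CC)cc1 | intermediate
10 | (3R,5Z,8Z)-3-{[(4-methoxybenzyl)oxy]methyl}-3-(triethylsilyloxy)undeca-5,8-dien-1-yne | COc1ccc(COC[C@](O[Si](CC)(CC)CC)(C#C)C/C=C\C/C=C\CC)cc1 | intermediate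
11 | (2R,4Z,7Z)-2-ethynyl-2-(triethylsilyloxy)deca-4,7-dien-1-ol | OC[C@](O[Si](CC)(CC)CC)(C#C)C/C=C\C/C=C\CC | intermediate
12 | (2R,4Z,7Z)-2-ethynyl-2-(triethylsilyloxy)deca-4,7-dienal | O=C[C@](O[Si](CC)(CC)CC)(C#C)C/C=C\C/C=C\CC | intermediate
13 | methyl (2Z,4S,6Z,9Z)-4-ethynyl-4-(triethylsilyloxy)dodeca-2,6,9-trienoate | COC(=O)/C=C\[C@](O[Si](CC)(CC)CC)(C#C)C/C=C\C/C=C\CC | intermediate
14 | (2Z,4S,6Z,9Z)-4-ethynyl-4-(triethylsilyloxy)dodeca-2,6,9-trien-1-ol | OC/C=C\[C@](O[Si](CC)(CC)CC)(C#C)C/C=C\C/C=C\CC | intermediate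
15 | methyl 4-chloro-4-oxobutanoate | COC(=O)CCC(Cl)=O | starting material
16 | bis(trimethylsilyl)acetylene | C[Si](C)(C)C#C[Si](C)(C)C | starting material
17 | methyl 4-oxo-6-(trimethylsilyl)hex-5-ynoate | COC(=O)CCC(=O)C#C[Si](C)(C)C | intermediate
18 | methyl (4R)-4-hydroxy-6-(trimethylsilyl)hex-5-ynoate | COC(=O)CC[C@@H](O)C#C[Si](C)(C)C | intermediate
19 | methyl (4R)-4-acetoxy-6-(trimethylsilyl)hex-5-ynoate | COC(=O)CC[C@@H](OC(C)=O)C#C[Si](C)(C)C | intermediate
20 | methyl (4R)-4-acetoxy-6-iodohex-5-ynoate | COC(=O)CC[C@@H](OC(C)=O)C#CI | intermediate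
21 | methyl (4R,5Z)-4-acetoxy-6-iodohex-5-enoate | COC(=O)CC[C@@H](OC(C)=O)/C=C\I | intermediate
22 | methyl (4R,5Z,9S,10Z)-4-acetoxy-12-hydroxy-9-[(2Z,5Z)-octa-2,5-dien-1-yl]-9-(triethylsilyloxy)dodeca-5,10-dien-7-ynoate | CC/C=C\C/C=C\C[C@](O[Si](CC)(CC)CC)(/C=C\CO)C#C/C=C\[C@@H](CCC(=O)OC)OC(C)=O | intermediate
23 | methyl (4R,5Z,9S,10Z)-4-acetoxy-9-[(2Z,5Z)-octa-2,5-dien-1-yl]-12-oxo-9-(triethylsilyloxy)dodeca-5,10-dien-7-ynoate | CC/C=C\C/C=C\C[C@](O[Si](CC)(CC)CC)(/C=C\C=O)C#C/C=C\[C@@H](CCC(=O)OC)OC(C)=O | intermediate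
24 | methyl (4R,5Z,7E)-4-acetoxy-7-[(5S)-5-[(2Z,5Z)-octa-2,5-dien-1-yl]-2-oxo-5-(triethylsilyloxy)cyclopent-3-en-1-ylidene]hept-5-enoate | CC/C=C\C/C=C\C[C@]1(O[Si](CC)(CC)CC)C=CC(=O)/C1=C/C=C\[C@@H](CCC(=O)OC)OC(C)=O | intermediate
25 | methyl (4R,5Z,7E)-4-acetoxy-7-[(5S)-5-hydroxy-5-[(2Z,5Z)-octa-2,5-dien-1-yl]-2-oxocyclopent-3-en-1-ylidene]hept-5-enoate | CC/C=C\C/C=C\C[C@]1(O)C=CC(=O)/C1=C/C=C\[C@@H](CCC(=O)OC)OC(C)=O | intermediate
26 | methyl (4R,5Z,7E)-4-acetoxy-7-[(5S)-5-acetoxy-5-[(2Z,5Z)-octa-2,5-dien-1-yl]-2-oxocyclopent-3-en-1-ylidene]hept-5-enoate | CC/C=C\C/C=C\C[C@]1(OC(C)=O)C=CC(=O)/C1=C/C=C\[C@@H](CCC(=O)OC)OC(C)=O | target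

**Step count and risks**

Total step count: 22. Longest linear sequence: 17 steps (steps 1–12, then 18–22). The iodoalkene 21 comes from a 5-step branch (steps 13–17).

Steps most likely to fail:

1. Step 20 (the labelled step). The acyl rhodium hydride may lose CO before the alkyne inserts, the cis enal may isomerise so that C9 can no longer reach C8, or the conjugated enyne may bind the catalyst without turnover. The fallback uses known chemistry and runs from 23 to 25. Nickel-catalysed reductive cyclisation of the ynal (Ni(cod)2, PBu3, Et3SiH, THF, 0 °C to rt) forms C8–C9 by oxidative cyclisation of alkyne and aldehyde on zerovalent nickel and places hydrogen on C7 syn to the new bond. It should give methyl (4R,5Z)-4-acetoxy-7-[(5S)-5-[(2Z,5Z)-octa-2,5-dien-1-yl]-2,5-bis(triethylsilyloxy)cyclopent-3-en-1-ylidene]hept-5-enoate F1 (ring C2 epimers, H7 cis to ring C2). HF·pyridine (THF, 0 °C to rt) then removes both silyl groups to give methyl (4R,5Z)-4-acetoxy-7-[(5S)-2,5-dihydroxy-5-[(2Z,5Z)-octa-2,5-dien-1-yl]cyclopent-3-en-1-ylidene]hept-5-enoate F2. MnO2 (CH2Cl2, rt) oxidises only the secondary, doubly allylic alcohol and gives 25, which re-enters the route at step 22.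

2. Step 5. The skipped diyne may be over-reduced or only half reduced, or the alkenes may isomerise, giving mixtures that cannot be separated. The fallback builds the diene by olefination and runs from 3 to 7. CH2=CHMgBr with CuI (cat.) in THF at −30 to 0 °C opens the epoxide of 3 at its CH2 group to give (2R)-2-{[(4-methoxybenzyl)oxy]methyl}pent-4-ene-1,2-diol F3. Lemieux–Johnson cleavage (OsO4 cat., NaIO4, 2,6-lutidine, dioxane/H2O) gives the hydroxy aldehyde as its lactol (4S)-4-{[(4-methoxybenzyl)oxy]methyl}oxolane-2,4-diol F4. Separately, (Z)-hex-3-en-1-ol is converted by the Appel reaction (CBr4, PPh3, CH2Cl2) into (Z)-1-bromohex-3-ene F5 and then with PPh3 (MeCN, reflux) into [(3Z)-hex-3-en-1-yl]triphenylphosphonium bromide F6. Wittig reaction of F4 with F6 and NaN(SiMe3)2 in excess (THF, −78 °C to rt) should form the C14=C15 Z alkene and give 7.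

3. Step 7. Cleavage of the neopentyl-type primary silyl ether by the chlorosulfonium salt may be sluggish, or the tertiary silyl ether may be lost in part. The fallback reverses the order of oxidation and protection and runs from 7 to 9. TEMPO (cat.) with PhI(OAc)2 (CH2Cl2, rt) oxidises only the primary hydroxyl of 7, since the tertiary one cannot be oxidised, to (2S,4Z,7Z)-2-hydroxy-2-{[(4-methoxybenzyl)oxy]methyl}deca-4,7-dienal F7. Et3SiOTf with 2,6-lutidine (CH2Cl2, −78 °C) then silylates the tertiary hydroxyl and gives 9.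

**Further compounds**

F1 | step 20 | methyl (4R,5Z)-4-acetoxy-7-[(5S)-5-[(2Z,5Z)-octa-2,5-dien-1-yl]-2,5-bis(triethylsilyloxy)cyclopent-3-en-1-ylidene]hept-5-enoate (ring C2 epimers, H7 cis to ring C2) | CC/C=C\C/C=C\C[C@]1(O[Si](CC)(CC)CC)C=CC(O[Si](CC)(CC)CC)/C1=C/C=C\[C@@H](CCC(=O)OC)OC(C)=O
F2 | step 20 | methyl (4R,5Z)-4-acetoxy-7-[(5S)-2,5-dihydroxy-5-[(2Z,5Z)-octa-2,5-dien-1-yl]cyclopent-3-en-1-ylidene]hept-5-enoate (ring C2 epimers, H7 cis to ring C2) | CC/C=C\C/C=C\C[C@]1(O)C=CC(O)/C1=C/C=C\[C@@H](CCC(=O)OC)OC(C)=O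
F3 | step 5 | (2R)-2-{[(4-methoxybenzyl)oxy]methyl}pent-4-ene-1,2-diol | COc1ccc(COC[C@](O)(CO)CC=C)cc1
F4 | step 5 | (4S)-4-{[(4-methoxybenzyl)oxy]methyl}oxolane-2,4-diol (anomers) | COc1ccc(COC[C@]2(O)COC(O)C2)cc1
F5 | step 5 | (Z)-1-bromohex-3-ene | CC/C=C\CCBr
F6 | step 5 | [(3Z)-hex-3-en-1-yl]triphenylphosphonium bromide | CC/C=C\CC[P+](c1ccccc1)(c1ccccc1)c1ccccc1.[Br-]
F7 | step 7 | (2S,4Z,7Z)-2-hydroxy-2-{[(4-methoxybenzyl)oxy]methyl}deca-4,7-dienal | COc1ccc(COC[C@](O)(C=O)C/C=C\C/C=C\CC)cc1
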